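**Plan**

1. Retrosynthesis: the three aryl O–CH3 bonds are cut first (catechols back to guaiacols), then all five aryl C–Br bonds in one operation, then the two aryl–CH2 bonds that join the central ring B to rings A and C.
2. Forward: guaiacol (ring B) is benzylated para to its hydroxyl by vanillyl alcohol (ring A), then para to its methoxyl by a second vanillyl alcohol (ring C). Fivefold bromination and demethylation follow.
3. Enabling feature: each ring is a benzene with CH2 on C1 and oxygens on C3 and C4, and its bromines lie on C5 (ortho to the C4 oxygen) and, in rings A and C, on the adjoining C6. With O4 as free OH and O3 as OMe, these are the ortho-to-hydroxyl and para-to-methoxyl carbons of a 4-alkylguaiacol. In ring B, C6 already carries a CH2, so that ring takes one bromine only.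
4. No ring is formed (all three benzene rings come from the starting materials) and the target has no stereocentre, so no stereocontrol is needed.

Key step: step 3

Ring labels: ring B bears both CH2 groups; ring A is the benzyl group para to the hydroxyl of ring B; ring C is the benzyl group para to its methoxyl.

**Route**

Step 1
Reactants: 1 vanillyl alcohol (4-hydroxy-3-methoxybenzyl alcohol); 2 guaiacol (2-methoxyphenol)
Product: 3 4,4′-methylenebis(2-methoxyphenol) (bisguaiacol F)
Conditions: 2 (5 equiv, neat), TsOH·H2O (5 mol %), 70 °C; excess 2 distilled off, crystallisation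
Reagents that add atoms: none
Why: Acid-catalysed Friedel–Crafts benzylation in which the 4-hydroxy-3-methoxybenzyl cation (protonated p-quinone methide) from 1 should attack guaiacol mainly para to its hydroxyl, the large excess of 2 suppressing further benzylation of 3.

Step 2
Reactants: 3 bisguaiacol F; 1 vanillyl alcohol
Product: 4 4,5-bis(4-hydroxy-3-methoxybenzyl)-2-methoxyphenol (tris-guaiacol)
Conditions: 3 (4 equiv), 1 added slowly, TsOH·H2O (10 mol %), 1,4-dioxane, 80 °C; unreacted 3 recovered by chromatography
Reagents that add atoms: none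
Why: Acid-catalysed Friedel–Crafts benzylation in which the 4-hydroxy-3-methoxybenzyl cation from 1 should attack one of the two equivalent rings of 3 at the carbon para to methoxyl, the preferred site of a 4-alkylguaiacol whose para-to-hydroxyl carbon is blocked, while ipso attack at the CH2-bearing carbon only regenerates 3 and the excess of 3 limits a second benzylation.

Step 3
Reactants: 4 tris-guaiacol
Product: 6 2-bromo-3,4-bis(2,3-dibromo-4-hydroxy-5-methoxybenzyl)-6-methoxyphenol (pentabromo tris-guaiacol), via tribromo tris-guaiacol 5 (not isolated)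
Conditions: Br2 (3.0 equiv), AcOH–CH2Cl2, 0 °C; then Br2 (2.05 equiv), 0 °C to rt, dark; aq NaHSO3
Reagents that add atoms: bromine, BrBr
Why: Each ring of 4 is a 4-alkylguaiacol that undergoes electrophilic aromatic substitution by Br2 through an oxygen-stabilised Wheland intermediate: the three carbons ortho to the free hydroxyls should react first at 0 °C to give tribromide 5, and the carbons para to methoxyl on rings A and C (between the CH2 and the new bromine) then take the fourth and fifth bromine. The closest known reactions are the bromination of creosol ortho to its hydroxyl and the stepwise conversion of vanillin into 5-bromovanillin and 5,6-dibromovanillin. No ring is closed and no stereocentre is formed. The step needs site selectivity (ortho to hydroxyl, then para to methoxyl, never the carbon between methoxyl and CH2) and must stop at five bromines; the order of directing power hydroxyl-ortho > methoxyl-para > methoxyl-ortho, the CH2 that already occupies the para-to-methoxyl carbon of ring B, and the metered 3 + 2 equivalents of Br2 should secure this. Ipso attack at the CH2-bearing carbons para to hydroxyl should stay reversible in the unbuffered medium, where HBr accumulates, and the bisulfite quench should reduce any bromodienone that remains. Because rings A and C become identical after demethylation, a bromine entering ring B at its other free carbon would still lead to the same target.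

Step 4
Reactants: 6 pentabromo tris-guaiacol
Product: 8 3-bromo-4,5-bis(2,3-dibromo-4,5-dihydroxybenzyl)benzene-1,2-diol (target), via tris(bromodioxaborole) 7 (not isolated)
Conditions: BBr3 (6 equiv), CH2Cl2, −78 °C to rt, Ar; then H2O, 0 °C
Reagents that add atoms: none
Why: BBr3 ether cleavage, in which each o-hydroxyanisole unit should form a B-bromo-1,3,2-benzodioxaborole with loss of MeBr by SN2 attack of bromide on the boron-activated methyl and aqueous work-up then frees the three catechols, the aryl C–Br and diarylmethane C–C bonds being inert to the reagent.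

**Compound list**

1 | vanillyl alcohol (4-hydroxy-3-methoxybenzyl alcohol) | COc1cc(CO)ccc1O | starting material
2 | guaiacol (2-methoxyphenol) | COc1ccccc1O | starting material
3 | 4,4′-methylenebis(2-methoxyphenol) (bisguaiacol F) | COc1cc(Cc2ccc(O)c(OC)c2)ccc1O | intermediate
4 | 4,5-bis(4-hydroxy-3-methoxybenzyl)-2-methoxyphenol | COc1cc(Cc2cc(OC)c(O)cc2Cc2ccc(O)c(OC)c2)ccc1O | intermediate
5 | 2-bromo-3,4-bis(3-bromo-4-hydroxy-5-methoxybenzyl)-6-methoxyphenol | COc1cc(Cc2cc(OC)c(O)c(Br)c2Cc2cc(OC)c(O)c(Br)c2)cc(Br)c1O | intermediate (not isolated)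
6 | 2-bromo-3,4-bis(2,3-dibromo-4-hydroxy-5-methoxybenzyl)-6-methoxyphenol | COc1cc(Cc2cc(OC)c(O)c(Br)c2Cc2cc(OC)c(O)c(Br)c2Br)c(Br)c(Br)c1O | intermediate
7 | 2,4-dibromo-5,6-bis[(2,6,7-tribromo-1,3,2-benzodioxaborol-5-yl)methyl]-1,3,2-benzodioxaborole | BrB1Oc2cc(Cc3cc4OB(Br)Oc4c(Br)c3Cc3cc4OB(Br)Oc4c(Br)c3Br)c(Br)c(Br)c2O1 | intermediate (not isolated)
8 | 3-bromo-4,5-bis(2,3-dibromo-4,5-dihydroxybenzyl)benzene-1,2-diol | Oc1cc(Cc2cc(O)c(O)c(Br)c2Cc2cc(O)c(O)c(Br)c2Br)c(Br)c(Br)c1O | target

**Step count**

Total steps: 4. Longest linear sequence: 4 steps (2 → 3 → 4 → 6 → 8).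

**Steps most likely to fail**

Step 3. Once the ortho-to-hydroxyl carbons are filled, bromine may attack the CH2-bearing carbons para to the free hydroxyls faster than the para-to-methoxyl carbons. The bromodienones formed could lose HBr to quinone methides (benzylic substitution) or expel a hydroxybenzyl cation (cleavage of an aryl–CH2 bond), and the bromine count may scatter around five. The fallback reverses the order of the two kinds of bromination under protecting-group control; it sets out from 4 and returns at 6. Acetylation (Ac2O, pyridine) should give 4,5-bis(4-acetoxy-3-methoxybenzyl)-2-methoxyphenyl acetate F1. With the hydroxyls masked, Br2 (2.1 equiv), NaOAc, AcOH, rt should enter only para to methoxyl on rings A and C, as in the bromination of O-acetylvanillin. Ring B has that carbon occupied, so the product should be 4,5-bis(4-acetoxy-2-bromo-5-methoxybenzyl)-2-methoxyphenyl acetate F2. Methanolysis (K2CO3, MeOH) frees 4,5-bis(2-bromo-4-hydroxy-5-methoxybenzyl)-2-methoxyphenol F3. Br2 (3.0 equiv) in AcOH–CH2Cl2 at 0 °C then fills the three open ortho-to-hydroxyl carbons, the fastest sites, to give 6.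

Step 2. The benzyl cation may discriminate poorly between the carbon para to methoxyl and the carbon ortho to hydroxyl, product 4 may be benzylated again, and 1 may condense with itself. The fallback fixes the site with a halogen; it sets out from 3 and returns at 4. Benzylation (BnBr, K2CO3, DMF) gives bis[4-(benzyloxy)-3-methoxyphenyl]methane F4. NBS (1 equiv) in MeCN at 0 °C should brominate one ring para to methoxyl to give 1-(benzyloxy)-4-[4-(benzyloxy)-3-methoxybenzyl]-5-bromo-2-methoxybenzene F5, with unreacted F4 recycled. Bromine–lithium exchange (n-BuLi, THF, −78 °C) gives {5-(benzyloxy)-2-[4-(benzyloxy)-3-methoxybenzyl]-4-methoxyphenyl}lithium F6. This adds to commercial 4-(benzyloxy)-3-methoxybenzaldehyde to give racemic {5-(benzyloxy)-2-[4-(benzyloxy)-3-methoxybenzyl]-4-methoxyphenyl}[4-(benzyloxy)-3-methoxyphenyl]methanol F7. Hydrogenolysis (H2, Pd/C, EtOAc–AcOH) removes the three benzyl ethers and the doubly benzylic hydroxyl and delivers 4.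

Step 1. The cation may also attack guaiacol para to methoxyl or ortho to hydroxyl and may benzylate 3 itself, so isomers and oligomers could prevent clean isolation of 3. The fallback builds the diarylmethane by carbonyl addition; it sets out from 2 and returns at 3. Para-bromination (NBS, MeCN, 0 °C) gives 4-bromo-2-methoxyphenol F8, and benzylation (BnBr, K2CO3, DMF) gives 1-(benzyloxy)-4-bromo-2-methoxybenzene F9. Bromine–lithium exchange (n-BuLi, THF, −78 °C) gives [4-(benzyloxy)-3-methoxyphenyl]lithium F10. Addition to 4-(benzyloxy)-3-methoxybenzaldehyde gives bis[4-(benzyloxy)-3-methoxyphenyl]methanol F11. Hydrogenolysis (H2, Pd/C, EtOAc–AcOH) cleaves both benzyl ethers and the benzhydrylic hydroxyl to give 3.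

**Further compounds**

F1 | step 3 | 4,5-bis(4-acetoxy-3-methoxybenzyl)-2-methoxyphenyl acetate | COc1cc(Cc2cc(OC)c(OC(C)=O)cc2Cc2ccc(OC(C)=O)c(OC)c2)ccc1OC(C)=O
F2 | step 3 | 4,5-bis(4-acetoxy-2-bromo-5-methoxybenzyl)-2-methoxyphenyl acetate | COc1cc(Cc2cc(OC)c(OC(C)=O)cc2Cc2cc(OC)c(OC(C)=O)cc2Br)c(Br)cc1OC(C)=O
F3 | step 3 | 4,5-bis(2-bromo-4-hydroxy-5-methoxybenzyl)-2-methoxyphenol | COc1cc(Cc2cc(OC)c(O)cc2Cc2cc(OC)c(O)cc2Br)c(Br)cc1O
F4 | step 2 | bis[4-(benzyloxy)-3-methoxyphenyl]methane | COc1cc(Cc2ccc(OCc3ccccc3)c(OC)c2)ccc1OCc1ccccc1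
F5 | step 2 | 1-(benzyloxy)-4-[4-(benzyloxy)-3-methoxybenzyl]-5-bromo-2-methoxybenzene | COc1cc(Cc2cc(OC)c(OCc3ccccc3)cc2Br)ccc1OCc1ccccc1
F6 | step 2 | {5-(benzyloxy)-2-[4-(benzyloxy)-3-methoxybenzyl]-4-methoxyphenyl}lithium | COc1cc(Cc2cc(OC)c(OCc3ccccc3)cc2[Li])ccc1OCc1ccccc1
F7 | step 2 | {5-(benzyloxy)-2-[4-(benzyloxy)-3-methoxybenzyl]-4-methoxyphenyl}[4-(benzyloxy)-3-methoxyphenyl]methanol (racemic) | COc1cc(Cc2cc(OC)c(OCc3ccccc3)cc2C(O)c2ccc(OCc3ccccc3)c(OC)c2)ccc1OCc1ccccc1
F8 | step 1 | 4-bromo-2-methoxyphenol | COc1cc(Br)ccc1O
F9 | step 1 | 1-(benzyloxy)-4-bromo-2-methoxybenzene | COc1cc(Br)ccc1OCc1ccccc1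
F10 | step 1 | [4-(benzyloxy)-3-methoxyphenyl]lithium | [Li]c1ccc(OCc2ccccc2)c(OC)c1
F11 | step 1 | bis[4-(benzyloxy)-3-methoxyphenyl]methanol | COc1cc(C(O)c2ccc(OCc3ccccc3)c(OC)c2)ccc1OCc1ccccc1
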